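**Retrosynthetic overview**

1. Ring C (the pyranone) is the only ring built and is closed last through the O1–C2 carbon–oxygen bond: the ring A phenol of an o-hydroxyaryl enaminone captures the iminium carbon (chromone annulation). Rings A and B are bought as benzenes.
2. In the same flask, ring B is joined to C3 after a C–O bond-forming dearomatisation (para-methoxyphenol → quinone monoketal) makes C1′ electrophilic; rearomatisation returns the 2′-OH and the 5′-OMe.
3. The ring B oxygen pattern is set by C–O chemistry on 3-bromo-4,5-dihydroxybenzaldehyde: regioselective O-methylation (5′-OMe), MOM on the 4′-oxygen, Baeyer–Villiger/Dakin oxidation of CHO to the 2′-OH.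
4. The prenyl group comes from a Suzuki–Miyaura coupling at the bromide next to the OMe.
5. One protecting group only (4′-O-MOM), removed in the last flask.

Assumption: kwakhurin has no stereocentre and the aryl–chromone axis is taken as freely rotating, so the target is achiral and no stereocontrol is needed.

**Route**

Step 1
Reactants: 1 3-bromo-4,5-dihydroxybenzaldehyde
Product: 2 3-bromo-5-hydroxy-4-methoxybenzaldehyde
Conditions: MeI (1.1 equiv), Li2CO3 (1.2 equiv), DMF, 45 °C
Reagents that add atoms: iodomethane, CI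
Why: The 4-OH (para to the aldehyde, ortho to Br) is the most acidic phenol, so a weak base forms only its phenoxide, which is methylated (regioselective Williamson O-alkylation).

Step 2
Reactants: 2 3-bromo-5-hydroxy-4-methoxybenzaldehyde
Product: 3 3-bromo-4-methoxy-5-(methoxymethoxy)benzaldehyde
Conditions: MOMCl (1.3 equiv), K2CO3 (1.5 equiv), acetone, 0 → 23 °C
Reagents that add atoms: chloromethyl methyl ether, COCCl
Why: Williamson-type O-alkylation of the remaining phenol masks the future 4′-oxygen, so that only one free phenol is present in the later oxidation.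

Step 3
Reactants: 3 3-bromo-4-methoxy-5-(methoxymethoxy)benzaldehyde
Product: 5 3-bromo-4-methoxy-5-(methoxymethoxy)phenol, via aryl formate 4 (not isolated)
Conditions: mCPBA (1.2 equiv), CH2Cl2, 0 → 23 °C; then K2CO3 (0.1 equiv), MeOH, 0 °C
Reagents that add atoms: 3-chloroperbenzoic acid, OOC(=O)c1cccc(Cl)c1
Why: Baeyer–Villiger (Dakin-type) oxidation, in which the electron-rich aryl group para to OMe migrates to give the aryl formate that is methanolysed to the phenol; no alkene is present yet, so the peracid is safe.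

Step 4
Reactants: 5 3-bromo-4-methoxy-5-(methoxymethoxy)phenol; 6 4,4,5,5-tetramethyl-2-(3-methylbut-2-en-1-yl)-1,3,2-dioxaborolane (prenylboronic acid pinacol ester, 2 equiv)
Product: 7 4-methoxy-3-(methoxymethoxy)-5-(3-methylbut-2-en-1-yl)phenol
Conditions: PdCl2(dppf) (5 mol %), K3PO4 (3 equiv), THF/H2O 10:1, 70 °C
Reagents that add atoms: none
Why: Suzuki–Miyaura allylation; with chelating dppf the allyl–palladium intermediate equilibrates before reductive elimination, so the aryl group ends on the unsubstituted terminus (linear prenyl), and the free phenol is tolerated as its phenoxide.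

Step 5
Reactants: 8 1-(2,4-dihydroxyphenyl)ethan-1-one (2,4-dihydroxyacetophenone)
Product: 9 (E)-1-(2,4-dihydroxyphenyl)-3-(dimethylamino)prop-2-en-1-one
Conditions: Me2NCH(OiPr)2 (3 equiv), toluene, 80 °C
Reagents that add atoms: N,N-dimethylformamide diisopropyl acetal, CN(C)C(OC(C)C)OC(C)C
Why: Condensation of the methyl ketone with an amide acetal gives the thermodynamic E-enaminone; the isopropyl acetal is used because, unlike the methyl acetal, it does not O-alkylate the free phenols.

Step 6
Reactants: 7 4-methoxy-3-(methoxymethoxy)-5-(3-methylbut-2-en-1-yl)phenol; 9 (E)-1-(2,4-dihydroxyphenyl)-3-(dimethylamino)prop-2-en-1-one (1.3 equiv)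
Product: 12 kwakhurin, via quinone monoketal 10 (not isolated), via MOM-protected isoflavone 11 (not isolated)
Conditions: PhI(OAc)2 (1.05 equiv), MeOH, 0 °C, then evaporate; 9, CF3CO2H (1 equiv), (CF3)2CHOH/CH2Cl2 1:1, −20 → 23 °C; then 2 M HCl, MeOH, 45 °C
Reagents that add atoms: methanol, CO (one of the two equivalent ketal methoxy groups of 10 is kept as the 5′-OMe)
Why: Proposed new method: an oxidative, arylative chromone annulation in which the trivalent-iodine oxidant converts the para-methoxyphenol 7 in methanol into quinone monoketal 10 (known C–O dearomatisation), acid in the fluoroalcohol ionises 10 to an O-methyl oxocarbenium that is attacked at C1′ by the α-carbon of enaminone 9 (C3′ is deactivated as the α-carbon of the vinylogous ester formed by the 4′-OMOM group and the carbonyl), proton loss rearomatises ring B to the 2′-phenol, and the hydrogen-bonded ring A phenol then adds to the iminium carbon and expels dimethylamine, closing ring C through the O1–C2 bond before aqueous HCl removes the MOM group; the closest known reactions are the acid-promoted SN2′ substitution of quinone monoacetals by π-nucleophiles, the Nenitzescu reaction, and the electrophile-triggered chromone annulation of o-hydroxyaryl enaminones, which cyclise spontaneously at room temperature whereas open Nenitzescu adducts need separate forcing to give benzofurans.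

**Compound list**

1 | 3-bromo-4,5-dihydroxybenzaldehyde | O=Cc1cc(O)c(O)c(Br)c1 | starting material
2 | 3-bromo-5-hydroxy-4-methoxybenzaldehyde | O=Cc1cc(O)c(OC)c(Br)c1 | intermediate
3 | 3-bromo-4-methoxy-5-(methoxymethoxy)benzaldehyde | O=Cc1cc(OCOC)c(OC)c(Br)c1 | intermediate
4 | 3-bromo-4-methoxy-5-(methoxymethoxy)phenyl formate | O=COc1cc(OCOC)c(OC)c(Br)c1 | intermediate
5 | 3-bromo-4-methoxy-5-(methoxymethoxy)phenol | Oc1cc(OCOC)c(OC)c(Br)c1 | intermediate
6 | 4,4,5,5-tetramethyl-2-(3-methylbut-2-en-1-yl)-1,3,2-dioxaborolane | CC(C)=CCB1OC(C)(C)C(C)(C)O1 | starting material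
7 | 4-methoxy-3-(methoxymethoxy)-5-(3-methylbut-2-en-1-yl)phenol | Oc1cc(OCOC)c(OC)c(CC=C(C)C)c1 | intermediate
8 | 1-(2,4-dihydroxyphenyl)ethan-1-one | CC(=O)c1ccc(O)cc1O | starting material
9 | (E)-1-(2,4-dihydroxyphenyl)-3-(dimethylamino)prop-2-en-1-one | CN(C)/C=C/C(=O)c1ccc(O)cc1O | intermediate
10 | 4,4-dimethoxy-3-(methoxymethoxy)-5-(3-methylbut-2-en-1-yl)cyclohexa-2,5-dien-1-one | O=C1C=C(CC=C(C)C)C(OC)(OC)C(OCOC)=C1 | intermediate
11 | 7-hydroxy-3-[6-hydroxy-3-methoxy-4-(methoxymethoxy)-2-(3-methylbut-2-en-1-yl)phenyl]-4H-chromen-4-one | COCOc1cc(O)c(-c2coc3cc(O)ccc3c2=O)c(CC=C(C)C)c1OC | intermediate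
12 | kwakhurin, 3-[4,6-dihydroxy-3-methoxy-2-(3-methylbut-2-en-1-yl)phenyl]-7-hydroxy-4H-chromen-4-one | COc1c(O)cc(O)c(-c2coc3cc(O)ccc3c2=O)c1CC=C(C)C | target

**Step count**

Total steps: 6. Longest linear sequence: 5 (steps 1, 2, 3, 4, 6).

**Three steps most likely to fail**

Step 6 (the new step). The main risks are closure by the new 2′-oxygen instead of the ring A oxygen (giving the isomeric 3-aroylbenzofuran), attack at C3′, and acid damage to the prenyl group. The fallback uses known chemistry only; it sets out from 7 (with 8 for the chromone partner) and comes back to the route at 12.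
- Phenol 7 is protected (MOMCl, K2CO3) to 2-methoxy-1,5-bis(methoxymethoxy)-3-(3-methylbut-2-en-1-yl)benzene F1.
- F1 is brominated para to the 4′-OMOM group (NBS, MeCN, 0 °C) to 2-bromo-4-methoxy-1,5-bis(methoxymethoxy)-3-(3-methylbut-2-en-1-yl)benzene F2.
- Bromine–lithium exchange (n-BuLi, THF, −78 °C), B(OiPr)3 and mild acid give [3-methoxy-4,6-bis(methoxymethoxy)-2-(3-methylbut-2-en-1-yl)phenyl]boronic acid F3.
- In parallel, 8 is protected at the 4-OH (MOMCl, K2CO3, acetone) to 1-[2-hydroxy-4-(methoxymethoxy)phenyl]ethan-1-one F4, condensed with DMF dimethyl acetal to (E)-3-(dimethylamino)-1-[2-hydroxy-4-(methoxymethoxy)phenyl]prop-2-en-1-one F5, and cyclised with I2 to 3-iodo-7-(methoxymethoxy)-4H-chromen-4-one F6.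
- Suzuki–Miyaura coupling of F3 with F6 (Pd(OAc)2, SPhos, K3PO4, toluene/H2O) gives 3-[3-methoxy-4,6-bis(methoxymethoxy)-2-(3-methylbut-2-en-1-yl)phenyl]-7-(methoxymethoxy)-4H-chromen-4-one F7.
- 2 M HCl in MeOH then gives 12. Here the pyranone is already in place before the 2′-oxygen is freed, so the benzofuran pathway is closed.

Step 4. The risks are branched (1,1-dimethylallyl) product and protodeboronation of the allylboronate. The fallback sets out from 5 and comes back at 7. Bromide 5 is coupled with allylboronic acid pinacol ester (PdCl2(dppf), K3PO4), where the two allyl termini are identical, to give 4-methoxy-3-(methoxymethoxy)-5-(prop-2-en-1-yl)phenol F8. Cross-metathesis of F8 with 2-methylbut-2-ene (as solvent) using the second-generation Grubbs catalyst RuCl2(=CHPh)(PCy3)(H2IMes) at 40 °C then gives 7.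

Step 5. The risk is incomplete condensation or O-alkylation because both phenols are free. The fallback sets out from 8 and comes back at 9. Ketone 8 is C-formylated (HCO2Et, NaH, THF) and cyclodehydrated with HCl/AcOH to 7-hydroxy-4H-chromen-4-one F9. Dimethylamine (2 M in THF, EtOH, 23 °C) then adds to C2 of F9 and opens the pyranone to give 9.

**Further compounds**

F1 | step 6 | 2-methoxy-1,5-bis(methoxymethoxy)-3-(3-methylbut-2-en-1-yl)benzene | COCOc1cc(OCOC)c(OC)c(CC=C(C)C)c1
F2 | step 6 | 2-bromo-4-methoxy-1,5-bis(methoxymethoxy)-3-(3-methylbut-2-en-1-yl)benzene | COCOc1cc(OCOC)c(OC)c(CC=C(C)C)c1Br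
F3 | step 6 | [3-methoxy-4,6-bis(methoxymethoxy)-2-(3-methylbut-2-en-1-yl)phenyl]boronic acid | COCOc1cc(OCOC)c(OC)c(CC=C(C)C)c1B(O)O
F4 | step 6 | 1-[2-hydroxy-4-(methoxymethoxy)phenyl]ethan-1-one | CC(=O)c1ccc(OCOC)cc1O
F5 | step 6 | (E)-3-(dimethylamino)-1-[2-hydroxy-4-(methoxymethoxy)phenyl]prop-2-en-1-one | CN(C)/C=C/C(=O)c1ccc(OCOC)cc1O
F6 | step 6 | 3-iodo-7-(methoxymethoxy)-4H-chromen-4-one | COCOc1ccc2c(c1)occ(I)c2=O
F7 | step 6 | 3-[3-methoxy-4,6-bis(methoxymethoxy)-2-(3-methylbut-2-en-1-yl)phenyl]-7-(methoxymethoxy)-4H-chromen-4-one | COCOc1ccc2c(c1)occ(-c1c(OCOC)cc(OCOC)c(OC)c1CC=C(C)C)c2=O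
F8 | step 4 | 4-methoxy-3-(methoxymethoxy)-5-(prop-2-en-1-yl)phenol | Oc1cc(OCOC)c(OC)c(CC=C)c1
F9 | step 5 | 7-hydroxy-4H-chromen-4-one | O=c1ccoc2cc(O)ccc12
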